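**Plan**

- Locants: ring B of the dihydronaphthalene is C1 (bears the pyranone) – C2 (CO2Me) – C3 (CO2H) = C4 – C4a/C8a (arene); the pyranone is attached through C3′.
- Cuts, in retrosynthetic order: (i) C3=C4 of ring B (aldol/Perkin retron), giving an o-formylaryl succinate half-ester; (ii) C1–C3′, as benzylic C1–H plus a 3-iodopyranone; (iii) C1–C2 (Stobbe, then hydrogenation), back to 2-bromo-4,5-dimethoxybenzaldehyde and dimethyl succinate.
- Enabling feature: with ring B opened at C3=C4, C4 is an aryl aldehyde ortho (through C4a–C8a) to the benzylic C1H2. A catalytic chiral imine on C4 holds Pd(II) in a six-membered palladacycle at C1, and the same aldehyde afterwards closes ring B onto C3. The C2 ester/C3 acid pattern is that of a Stobbe half-ester, so neither carboxyl is ever protected.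
- Forward order: Stobbe (C1=C2), asymmetric hydrogenation, formylation (C4), C–H coupling (C1–C3′), Perkin cyclisation closing the six-membered ring B (the only ring built; the arene and pyranone rings are purchased), then removal of the methyl ethers and the benzyl ester.
- Stereochemistry: C2 from Rh–bisphospholane hydrogenation; C1 from the chiral transient directing group in the C–H coupling; the 1,2-trans relation is also the thermodynamic one, so C2 is self-correcting by enolisation.

Key step: step 6

Assumption: the senses of induction of (S,S)-Et-DuPHOS–Rh (R acid 5) and of L-tert-leucine (4R centre of 13) are taken by analogy with β-aryl itaconate half-esters and 2-alkylbenzaldehydes; if either proves opposite, the enantiomeric ligand or D-tert-leucine is used.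

**Route**

Step 1
Reactants: 1 2-bromo-4,5-dimethoxybenzaldehyde; 2 dimethyl succinate
Product: 4 (E)-4-(2-bromo-4,5-dimethoxyphenyl)-3-(methoxycarbonyl)but-3-enoic acid, via paraconate lactone 3 (not isolated)
Conditions: NaOMe (2.2 equiv), MeOH, reflux; then aq. HCl
Reagents that add atoms: none
Why: Stobbe condensation, in which the succinate enolate adds to the aldehyde, the alkoxide lactonises onto the distal ester (3) and E1cB opening should give the E alkylidene half-ester, leaving the future C2 carboxyl as methyl ester and the future C3 carboxyl as free acid exactly as in the target.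

Step 2
Reactants: 4 (E)-4-(2-bromo-4,5-dimethoxyphenyl)-3-(methoxycarbonyl)but-3-enoic acid
Product: 5 (R)-4-(2-bromo-4,5-dimethoxyphenyl)-3-(methoxycarbonyl)butanoic acid
Conditions: H2 (5 bar), [Rh(cod)((S,S)-Et-DuPHOS)]BF4 (1 mol %), Et3N (1 equiv), MeOH, rt; then aq. citric acid
Reagents that add atoms: none
Why: Rh(I)–bisphospholane asymmetric hydrogenation of a β-aryl itaconate half-ester (two-point binding through alkene and carboxylate) should set the C2 stereocentre by catalyst control and leave the aryl bromide untouched.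

Step 3
Reactants: 5 (R)-4-(2-bromo-4,5-dimethoxyphenyl)-3-(methoxycarbonyl)butanoic acid
Product: 6 (R)-4-(2-formyl-4,5-dimethoxyphenyl)-3-(methoxycarbonyl)butanoic acid
Conditions: Pd(OAc)2 (1 mol %), n-BuPAd2 (3 mol %), TMEDA (2 equiv), CO/H2 (1:1, 5 bar), toluene, 100 °C
Reagents that add atoms: carbon monoxide, [C-]#[O+]
Why: Pd-catalysed reductive carbonylation (formylation) of the aryl bromide should install the ortho aldehyde (future C4) without affecting the ester, the acid (held as ammonium salt) or the α-stereocentre.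

Step 4
Reactants: 7 2-oxo-2H-pyran-6-carboxylic acid
Product: 8 benzyl 2-oxo-2H-pyran-6-carboxylate
Conditions: BnBr (1.1 equiv), KHCO3 (1.2 equiv), DMF, rt
Reagents that add atoms: benzyl bromide, BrCc1ccccc1
Why: carboxylate O-alkylation (SN2) under weak bicarbonate base should esterify the acid without opening the base-sensitive pyranone.

Step 5
Reactants: 8 benzyl 2-oxo-2H-pyran-6-carboxylate
Product: 10 benzyl 3-iodo-2-oxo-2H-pyran-6-carboxylate, via iodochloride adduct 9 (not isolated)
Conditions: ICl (1.2 equiv), CH2Cl2, 0 °C to rt; then Et3N (1.5 equiv), 0 °C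
Reagents that add atoms: iodine monochloride, ClI
Why: electrophilic addition of ICl across C3=C4 (iodine at C3, the position not deactivated by the 6-ester) followed by E1cB loss of HCl, the addition–elimination α-halogenation known for 2-pyranones, should give the 3-iodide.

Step 6
Reactants: 6 (R)-4-(2-formyl-4,5-dimethoxyphenyl)-3-(methoxycarbonyl)butanoic acid; 10 benzyl 3-iodo-2-oxo-2H-pyran-6-carboxylate (1.5 equiv)
Product: 13 (3S,4R)-4-[6-(benzyloxycarbonyl)-2-oxo-2H-pyran-3-yl]-4-(2-formyl-4,5-dimethoxyphenyl)-3-(methoxycarbonyl)butanoic acid, via tert-leucine imine 11 (not isolated), via coupled imine 12 (not isolated)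
Conditions: Pd(OAc)2 (10 mol %), L-tert-leucine (20 mol %), AgTFA (2 equiv), HFIP/AcOH (9:1), 80 °C
Reagents that add atoms: none
Why: L-tert-leucine condenses reversibly with the aldehyde of 6 to imine 11, whose imine N and carboxylate O bind Pd(II); concerted metalation–deprotonation of one benzylic C1–H gives a six-membered palladacycle (Pd–C1–C8a–C4a–C4=N), oxidative addition of iodide 10 gives Pd(IV), C(sp3)–C(sp2) reductive elimination with retention forms the C1–C3′ bond (12), and AgTFA removes iodide while hydrolysis releases 13 and the amino acid. The closest known reaction type is the Pd(II)-catalysed enantioselective benzylic C(sp3)–H arylation of 2-alkylbenzaldehydes with aryl iodides under a chiral amino-acid transient directing group. No ring of the target closes here; the only ring formed is the transient palladacycle, and ring B is closed in step 7. The new centre C1 (4R in 13) should be set by the tert-butyl group of the transient imine, which differentiates the two diastereotopic benzylic hydrogens in the metalation step, while the existing C2 centre lies outside the palladacycle and is in any case equilibrated to trans after ring closure. The step needs site selectivity for the benzylic CH2 over the aryl C5–H, which the [6,5]-fused chelate and the flanking of C5–H by CHO and OMe should secure, and it needs single coupling, which is secured because the product C1–H is tertiary.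

Step 7
Reactants: 13 (3S,4R)-4-[6-(benzyloxycarbonyl)-2-oxo-2H-pyran-3-yl]-4-(2-formyl-4,5-dimethoxyphenyl)-3-(methoxycarbonyl)butanoic acid
Product: 16 (1R,2R)-1-[6-(benzyloxycarbonyl)-2-oxo-2H-pyran-3-yl]-6,7-dimethoxy-2-(methoxycarbonyl)-1,2-dihydronaphthalene-3-carboxylic acid, via mixed anhydride 14 (not isolated), via cyclised anhydride 15 (not isolated)
Conditions: Ac2O, NaOAc (2 equiv), 100 °C; then THF/H2O, rt
Reagents that add atoms: none
Why: intramolecular Perkin condensation, in which mixed anhydride 14 enolises at C3, adds to the ortho aldehyde (6-exo-trig aldol closing ring B) and eliminates acetate to give the C3=C4 alkene, while C2 (α to the ester, allylic) can equilibrate to the favoured trans (1R,2R) arrangement without involving C1.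

Step 8
Reactants: 16 (1R,2R)-1-[6-(benzyloxycarbonyl)-2-oxo-2H-pyran-3-yl]-6,7-dimethoxy-2-(methoxycarbonyl)-1,2-dihydronaphthalene-3-carboxylic acid
Product: 17 (1R,2R)-1-(6-carboxy-2-oxo-2H-pyran-3-yl)-6,7-dihydroxy-2-(methoxycarbonyl)-1,2-dihydronaphthalene-3-carboxylic acid (CNP0239263.1)
Conditions: BBr3 (8 equiv), CH2Cl2, −78 °C to 0 °C; then ice–water
Reagents that add atoms: none
Why: Lewis-acid dealkylation with BBr3 should cleave the two aryl methyl ethers and the benzyl ester at low temperature, conditions under which the hindered aliphatic methyl ester, the pyranone and the C3=C4 alkene should survive.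

**Compound list**

1 | 2-bromo-4,5-dimethoxybenzaldehyde | COc1cc(Br)c(C=O)cc1OC | starting material
2 | dimethyl succinate | COC(=O)CCC(=O)OC | starting material
3 | methyl 2-(2-bromo-4,5-dimethoxyphenyl)-5-oxotetrahydrofuran-3-carboxylate (Stobbe paraconate lactone, diastereomer mixture) | COC(=O)C1CC(=O)OC1c1cc(OC)c(OC)cc1Br | intermediate
4 | (E)-4-(2-bromo-4,5-dimethoxyphenyl)-3-(methoxycarbonyl)but-3-enoic acid | COC(=O)/C(CC(=O)O)=C/c1cc(OC)c(OC)cc1Br | intermediate
5 | (R)-4-(2-bromo-4,5-dimethoxyphenyl)-3-(methoxycarbonyl)butanoic acid | COC(=O)[C@@H](CC(=O)O)Cc1cc(OC)c(OC)cc1Br | intermediate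
6 | (R)-4-(2-formyl-4,5-dimethoxyphenyl)-3-(methoxycarbonyl)butanoic acid | COC(=O)[C@@H](CC(=O)O)Cc1cc(OC)c(OC)cc1C=O | intermediate
7 | 2-oxo-2H-pyran-6-carboxylic acid | O=C(O)c1cccc(=O)o1 | starting material
8 | benzyl 2-oxo-2H-pyran-6-carboxylate | O=C(OCc1ccccc1)c1cccc(=O)o1 | intermediate
9 | benzyl 4-chloro-3-iodo-2-oxo-3,4-dihydro-2H-pyran-6-carboxylate (diastereomer mixture) | O=C1OC(C(=O)OCc2ccccc2)=CC(Cl)C1I | intermediate
10 | benzyl 3-iodo-2-oxo-2H-pyran-6-carboxylate | O=C(OCc1ccccc1)c1ccc(I)c(=O)o1 | intermediate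
11 | (E)-imine of aldehyde 6 with L-tert-leucine | COC(=O)[C@@H](CC(=O)O)Cc1cc(OC)c(OC)cc1/C=N/[C@@H](C(C)(C)C)C(=O)O | intermediate
12 | (E)-imine of aldehyde 13 with L-tert-leucine | COC(=O)[C@@H](CC(=O)O)[C@H](c1cc(OC)c(OC)cc1/C=N/[C@@H](C(C)(C)C)C(=O)O)c1ccc(C(=O)OCc2ccccc2)oc1=O | intermediate
13 | (3S,4R)-4-[6-(benzyloxycarbonyl)-2-oxo-2H-pyran-3-yl]-4-(2-formyl-4,5-dimethoxyphenyl)-3-(methoxycarbonyl)butanoic acid | COC(=O)[C@@H](CC(=O)O)[C@H](c1cc(OC)c(OC)cc1C=O)c1ccc(C(=O)OCc2ccccc2)oc1=O | intermediate
14 | mixed acetic anhydride of acid 13 | COC(=O)[C@@H](CC(=O)OC(C)=O)[C@H](c1cc(OC)c(OC)cc1C=O)c1ccc(C(=O)OCc2ccccc2)oc1=O | intermediate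
15 | mixed acetic anhydride of acid 16 | COC(=O)[C@H]1C(C(=O)OC(C)=O)=Cc2cc(OC)c(OC)cc2[C@@H]1c1ccc(C(=O)OCc3ccccc3)oc1=O | intermediate
16 | (1R,2R)-1-[6-(benzyloxycarbonyl)-2-oxo-2H-pyran-3-yl]-6,7-dimethoxy-2-(methoxycarbonyl)-1,2-dihydronaphthalene-3-carboxylic acid | COC(=O)[C@H]1C(C(=O)O)=Cc2cc(OC)c(OC)cc2[C@@H]1c1ccc(C(=O)OCc3ccccc3)oc1=O | intermediate
17 | (1R,2R)-1-(6-carboxy-2-oxo-2H-pyran-3-yl)-6,7-dihydroxy-2-(methoxycarbonyl)-1,2-dihydronaphthalene-3-carboxylic acid | COC(=O)[C@H]1C(C(=O)O)=Cc2cc(O)c(O)cc2[C@@H]1c1ccc(C(=O)O)oc1=O | target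

**Step count and risks**

Total step count: 8. Longest linear sequence: 6 (steps 1, 2, 3, 6, 7, 8).

Steps most likely to fail:

Step 6. The cyclometalation at the β-branched benzylic CH2 may be slow, so that β-hydride elimination from the palladacycle (dehydrogenation towards the alkylidene succinate) or insufficient facial discrimination by the transient imine takes over. The fallback sets out from 4. Copper(I)-catalysed enantioselective conjugate borylation of the alkylidene half-ester as its carboxylate (B2pin2, CuCl, Josiphos-type ligand, NaOtBu, MeOH, THF) places boron on the benzylic β-carbon and should give (4R)-4-(2-bromo-4,5-dimethoxyphenyl)-3-(methoxycarbonyl)-4-(pinacolboryl)butanoic acid F1 as C3 epimers. Stereoretentive Suzuki–Miyaura coupling of this secondary benzylic boronate with iodide 10 (Pd2(dba)3, PPh3, Ag2O, THF, 70 °C) should give the aryl bromide F2. Palladium-catalysed formylation as in step 3 then returns to the route at 13, as C3 epimers that converge in step 7 because C2 of the ring equilibrates to trans.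

Step 7. Enolisation at C1 (benzylic and vinylogously acidified by the pyranone) under hot acetate may erode the C1 configuration, or the hindered anhydride may fail to enolise. The fallback sets out from 13. Thioesterification (EtSH, EDC, DMAP, CH2Cl2) gives the S-ethyl thioester F3. Soft enolisation at room temperature (MgBr2·OEt2, i-Pr2NEt, CH2Cl2) should trigger a direct intramolecular aldol addition to the cyclic β-hydroxy thioester F4. Dehydration with Martin sulfurane gives the unsaturated thioester F5, and silver(I)-assisted hydrolysis (AgNO3, THF/H2O) returns to the route at 16.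

Step 5. Iodonium attack may occur at C5 instead of C3, or addition to the ester-deactivated pyranone may not take place. The fallback sets out from 8. Bromine addition (Br2, CH2Cl2) gives the dibromide F6, and dehydrobromination with Et3N gives benzyl 3-bromo-2-oxo-2H-pyran-6-carboxylate F7. Copper-catalysed halogen exchange (NaI, CuI, trans-N,N′-dimethylcyclohexane-1,2-diamine, dioxane, 110 °C) returns to the route at 10.

Further compounds
F1 | step 6 | (4R)-4-(2-bromo-4,5-dimethoxyphenyl)-3-(methoxycarbonyl)-4-(4,4,5,5-tetramethyl-1,3,2-dioxaborolan-2-yl)butanoic acid (C3 epimers) | COC(=O)C(CC(=O)O)[C@H](c1cc(OC)c(OC)cc1Br)B1OC(C)(C)C(C)(C)O1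
F2 | step 6 | (4S)-4-[6-(benzyloxycarbonyl)-2-oxo-2H-pyran-3-yl]-4-(2-bromo-4,5-dimethoxyphenyl)-3-(methoxycarbonyl)butanoic acid (C3 epimers; same spatial arrangement at C4 as in 13) | COC(=O)C(CC(=O)O)[C@H](c1cc(OC)c(OC)cc1Br)c1ccc(C(=O)OCc2ccccc2)oc1=O
F3 | step 7 | S-ethyl thioester of acid 13 (same configuration) | COC(=O)[C@@H](CC(=O)SCC)[C@H](c1cc(OC)c(OC)cc1C=O)c1ccc(C(=O)OCc2ccccc2)oc1=O
F4 | step 7 | S-ethyl (1R,2R)-1-[6-(benzyloxycarbonyl)-2-oxo-2H-pyran-3-yl]-4-hydroxy-6,7-dimethoxy-2-(methoxycarbonyl)-1,2,3,4-tetrahydronaphthalene-3-carbothioate (C3/C4 diastereomers) | COC(=O)[C@H]1C(C(=O)SCC)C(O)c2cc(OC)c(OC)cc2[C@@H]1c1ccc(C(=O)OCc3ccccc3)oc1=O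
F5 | step 7 | S-ethyl (1R,2R)-1-[6-(benzyloxycarbonyl)-2-oxo-2H-pyran-3-yl]-6,7-dimethoxy-2-(methoxycarbonyl)-1,2-dihydronaphthalene-3-carbothioate | COC(=O)[C@H]1C(C(=O)SCC)=Cc2cc(OC)c(OC)cc2[C@@H]1c1ccc(C(=O)OCc3ccccc3)oc1=O
F6 | step 5 | benzyl 3,4-dibromo-2-oxo-3,4-dihydro-2H-pyran-6-carboxylate (diastereomer mixture) | O=C1OC(C(=O)OCc2ccccc2)=CC(Br)C1Br
F7 | step 5 | benzyl 3-bromo-2-oxo-2H-pyran-6-carboxylate | O=C(OCc1ccccc1)c1ccc(Br)c(=O)o1
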